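With an equilibrium constant of 1.85 L mol⁻¹ and a solubility of 0.65 M, the solid substrate feeds a starting material that competes with a second substrate for the same coupling partner.

    starting material + coupling partner ⇌ target (K1 = 1.85 L mol⁻¹, k1 = 0.132 L mol⁻¹ s⁻¹)
    second substrate + coupling partner → second product (k2 = 0.550 L mol⁻¹ s⁻¹)
    solid substrate ⇌ starting material, rate k3*(cs3 - [starting material]) while solid is left; crystals form when [starting material] > cs3 (cs3 = 0.65 M, k3 = 0.0625 s⁻¹)

solid substrate 1.0 M; coupling partner 1.20 M; second substrate 1.00 M; time 10 min

- at 10 min, what has stopped the reaction, if anything has (for what has run out or reacted, a solid counts together with what of it has only dissolved) (the coupling partner has run out first / forward and back rates have come level / all of the solid substrate has reacted / it is still moving)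
- amount of target at 10 min, in percent of the solid substrate charged
- amount of starting material at 10 min, in percent of the solid substrate charged

- as a solid, counted per litre of solution: solid substrate
- at the start none of the solid substrate is in solution
- what has only dissolved of solid substrate counts as not reacted
- starting material means what is dissolved; the solid is not counted in it
- the reaction counts as stopped when no species that holds the solid substrate changes by six tenths of a point or more over the second half of the time
- run time (flask): 10 min

I built the flask up one process at a time and reckoned end states, because the forward half-life of starting material by the coupling step alone, with the other concentrations as charged and the way back not counted, 0.073 min, is far shorter than 10 min. With the coupling step alone and the whole charge dissolved, the equilibrium balance gave 0.547 M of target.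

I then added the second step, which has no way back and a shorter half-life, 1.1 s. I let it take coupling partner equal to its whole charge, leaving a surplus of 0.200 M for free partner and target together. The same balance gave 0.124 M of target, but this required 0.876 M of starting material, more than the solubility.

With dissolution added, I took [starting material] at 0.65 M for as long as solid was left, and at equilibrium target then took a share 0.546 of the surplus, or 0.109 M. That left 0.241 M of solid, since the dissolved and coupled amounts came to less than the charge. The amount of target in this reckoning came from the equilibrium of the coupling step, which is thermodynamic control of that step. The quantity I carried forward was the crossing surplus, the surplus of coupling partner over second substrate at which the solid just disappears, for this charge of solid substrate, this solubility and this equilibrium constant, with the second substrate reckoned as consumed: 0.641 M. I expected forward and back rates of the coupling step to have come level, with 10.9% target and 65.0% starting material.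

The forecast chose "forward and back rates have come level", with target at 10.9% (10.5% to 11.3%) and starting material at 65% (64.5% to 65.5%), holding that “the reaction is stationary well before 10 min”. Its figures matched mine.

The simulation gave "forward and back rates have come level", with 10.9% target and 65.0% starting material.

In the flask, target already read 9.84% at 0.500 min, and the drag of dissolving did not change the conversion of solid substrate. The flask's surplus of 0.200 M lay below the crossing, and its solid substrate read 24.1% at 10.0 min. In the neighbour flask with 0.25 M of second substrate, the surplus was 0.950 M, above the crossing. The balance with the whole charge dissolved gave 0.470 M of target. That neighbour flask reached 47.0% target and 53.0% starting material, with its solid substrate at 0%.

The numbers stand for no real mixture; the rest is arithmetic.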